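**Plan**

- Retrosynthesis: ring B is cut at C4'–C5', C2'–C3' and C5'–C6' into a 3-(benzofuran-2-yl)-2,4-diprenylcyclobutenone and an alkoxyacetylene. The cyclobutenone is cut at the bond from benzofuran C2 to its C3, the furan ring at O1–C2 and C2=C3, and the 1,1-dimethylallyl group at C7–CMe2 (Claisen).
- Enabling feature: ring B is a pentasubstituted resorcinol with hydrogen only at C4' between O3' and O5', and with the prenyl groups at C2' and C6' flanking the benzofuranyl carbon C1'. A vinylketene O=C=C(prenyl)–C(aryl)=CH(prenyl) and HC≡C–OR deliver exactly this pattern.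
- Forward order: ring A is present in 2,4,6-trihydroxybenzaldehyde; the furan ring is closed next (dibromoalkene, copper C–O coupling), then the four-membered ring (ketene plus ynol ether, two molecules of one alkyne), then ring B by benzannulation.
- Protecting groups: the acetylene oxygen carries 2-(trimethylsilyl)ethyl and ring A carries triisopropylsilyl (TIPS) ethers, so that fluoride alone frees all four phenols. A plain alkyl ether on ring B would need nucleophilic dealkylation of a phenoxide-bearing ring or a Lewis acid that cyclises ortho-prenyl phenols.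
- Stereochemistry: the target has no stereocentre and no stereogenic alkene; the sp3 carbons of the cyclobutenones are racemic and become aromatic carbons.

Key step: step 10

Remark: ynol ether 21 is assumed to survive 80 °C long enough for the benzannulation, as primary-alkyl ynol ethers do. Benzofuran numbering is O1, C2, C3, C3a, C4–C7, C7a; the aryl ring carries primed numbers.

**Route**

Step 1
Reactants: 1 2,4,6-trihydroxybenzaldehyde; 2 1-bromo-3-methylbut-2-ene (prenyl bromide)
Product: 3 2,6-dihydroxy-4-[(3-methylbut-2-en-1-yl)oxy]benzaldehyde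
Conditions: K2CO3 (1.0 equiv), 2 (1.0 equiv), acetone, 0 → 20 °C
Reagents that add atoms: none
Why: Williamson etherification should take place on the 4-OH, which is para to the formyl group, the most acidic phenol and the only one not held in a hydrogen bond to the carbonyl.

Step 2
Reactants: 3 2,6-dihydroxy-4-[(3-methylbut-2-en-1-yl)oxy]benzaldehyde
Product: 4 2,4,6-trihydroxy-3-(2-methylbut-3-en-2-yl)benzaldehyde
Conditions: EtOH–H2O (4:1), 130 °C, sealed tube, argon
Reagents that add atoms: none
Why: Aromatic Claisen rearrangement ([3,3]-sigmatropic shift) joins the CMe2 terminus to a carbon ortho to the ether oxygen; the two ortho carbons of 3 are equivalent and the para carbon bears the formyl group, so one phenol should form, and the protic medium lets the shift run at moderate temperature.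

Step 3
Reactants: 4 2,4,6-trihydroxy-3-(2-methylbut-3-en-2-yl)benzaldehyde
Product: 5 2-hydroxy-3-(2-methylbut-3-en-2-yl)-4,6-bis[(triisopropylsilyl)oxy]benzaldehyde
Conditions: TIPSOTf (2.1 equiv), 2,6-lutidine, CH2Cl2, −78 → 0 °C
Reagents that add atoms: triisopropylsilyl trifluoromethanesulfonate, CC(C)[Si](C(C)C)(C(C)C)OS(=O)(=O)C(F)(F)F
Why: Silylation with a bulky silyl triflate is ruled by access, so the 4-OH and the 6-OH should react while the 2-OH, hydrogen-bonded to the formyl group and wedged against the quaternary carbon, stays free to become the furan oxygen.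

Step 4
Reactants: 5 2-hydroxy-3-(2-methylbut-3-en-2-yl)-4,6-bis[(triisopropylsilyl)oxy]benzaldehyde
Product: 6 2-(2,2-dibromoethenyl)-6-(2-methylbut-3-en-2-yl)-3,5-bis[(triisopropylsilyl)oxy]phenol
Conditions: CBr4, PPh3, Zn dust, CH2Cl2, 20 °C (ylide preformed); then 5, 0 → 20 °C
Reagents that add atoms: carbon tetrabromide, BrC(Br)(Br)Br
Why: Ramirez gem-dibromoolefination (first stage of the Corey–Fuchs sequence) converts the aldehyde into the 1,1-dibromoalkene under non-basic conditions, so the chelated phenol stays neutral and the silyl ethers should be untouched.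

Step 5
Reactants: 6 2-(2,2-dibromoethenyl)-6-(2-methylbut-3-en-2-yl)-3,5-bis[(triisopropylsilyl)oxy]phenol
Product: 7 2-bromo-7-(2-methylbut-3-en-2-yl)-4,6-bis[(triisopropylsilyl)oxy]-1-benzofuran
Conditions: CuI (5 mol %), K3PO4, THF, 80 °C
Reagents that add atoms: none
Why: Copper-catalysed intramolecular C–O coupling (Ullmann-type vinylation) of the phenol with the cis bromide of the dibromoalkene closes the furan ring and leaves the second bromine at C2 as the handle for metalation.

Step 6
Reactants: 8 ethoxyacetylene; 2 1-bromo-3-methylbut-2-ene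
Product: 10 1-ethoxy-5-methylhex-4-en-1-yne, via lithium ethoxyacetylide 9 (not isolated)
Conditions: n-BuLi, THF, −78 °C; then 2, DMPU, −78 → 20 °C
Reagents that add atoms: none
Why: Deprotonation of the terminal ynol ether and SN2 alkylation of the lithium acetylide by the allylic bromide in the presence of DMPU is the standard way to 1-alkoxy-1-alkynes.

Step 7
Reactants: 10 1-ethoxy-5-methylhex-4-en-1-yne (two molecules)
Product: 12 racemic 3-ethoxy-2,4-bis(3-methylbut-2-en-1-yl)cyclobut-2-en-1-one, via prenylketene 11 (not isolated)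
Conditions: toluene, 120 °C, sealed tube
Reagents that add atoms: none
Why: A 1-ethoxyalkyne loses ethylene by retro-ene reaction on heating, and the monoalkylketene is captured by unchanged 10 in a ketene–ynol ether [2+2] cycloaddition (nucleophilic alkyne carbon to the ketene carbonyl carbon); as both partners carry a prenyl group, this thermal dimerisation should give the 2,4-diprenyl-3-ethoxycyclobutenone directly, with C4 racemic.

Step 8
Reactants: 7 2-bromo-7-(2-methylbut-3-en-2-yl)-4,6-bis[(triisopropylsilyl)oxy]-1-benzofuran; 12 racemic 3-ethoxy-2,4-bis(3-methylbut-2-en-1-yl)cyclobut-2-en-1-one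
Product: 15 racemic 3-[7-(2-methylbut-3-en-2-yl)-4,6-bis[(triisopropylsilyl)oxy]-1-benzofuran-2-yl]-2,4-bis(3-methylbut-2-en-1-yl)cyclobut-2-en-1-one, via 2-lithiobenzofuran 13 (not isolated), via cyclobutenol adduct 14 (not isolated)
Conditions: n-BuLi, THF, −78 °C; then 12, −78 °C; then 1 M HCl, 0 → 20 °C
Reagents that add atoms: water, O
Why: Bromine–lithium exchange gives the 2-lithiobenzofuran, which adds 1,2 to the vinylogous ester carbonyl, and acid then ionises the tertiary allylic alcohol and hydrolyses the enol ether with 1,3-carbonyl transposition (Stork–Danheiser sequence), which puts the aryl group on C3 of the new enone; C4 stays racemic.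

Step 9
Reactants: 16 2-(trimethylsilyl)ethanol; 17 trichloroethylene
Product: 21 trimethyl[2-(ethynyloxy)ethyl]silane, via dichlorovinyl ether 18 (not isolated), via chloroethynyl ether 19 (not isolated), via lithium alkynyl ether 20 (not isolated)
Conditions: KH, THF, 0 °C; 17, −50 → 20 °C; n-BuLi (2.4 equiv), −78 → −40 °C; H2O, −78 °C
Reagents that add atoms: none
Why: The potassium alkoxide adds to dichloroacetylene formed in situ from trichloroethylene, n-BuLi then dehydrochlorinates the dichlorovinyl ether and exchanges the remaining chlorine for lithium, and the quench protonates the acetylide; this addition, β-elimination and halogen–lithium exchange sequence is the general trichloroethylene route to terminal ynol ethers.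

Step 10
Reactants: 15 racemic 3-[7-(2-methylbut-3-en-2-yl)-4,6-bis[(triisopropylsilyl)oxy]-1-benzofuran-2-yl]-2,4-bis(3-methylbut-2-en-1-yl)cyclobut-2-en-1-one; 21 trimethyl[2-(ethynyloxy)ethyl]silane
Product: 26 target as its 3'-[2-(trimethylsilyl)ethyl] ether 4,6-bis(triisopropylsilyl) ether (5'-OH free), via vinylketene 22 (not isolated), via vinylcyclobutenone 23 (not isolated), via dienylketene 24 (not isolated), via cyclohexadienone 25 (not isolated)
Conditions: 21 (3 equiv), toluene, 80 °C, sealed tube, argon
Reagents that add atoms: none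
Why: Danheiser benzannulation: at 80 °C cyclobutenone 15 opens in a four-electron electrocyclic step (C4 prenyl turning outward) to vinylketene 22, which the electron-rich alkyne 21 traps in a [2+2] cycloaddition that makes C4'–C5' and C2'–C3', the nucleophilic CH carbon of the ynol ether bonding to the ketene carbon. The 4-vinylcyclobutenone 23 opens reversibly to dienylketene 24, and ring B is closed by thermal six-electron (disrotatory) electrocyclisation between the ketene carbon and the prenyl-bearing alkene terminus (C5'–C6'), after which cyclohexadienone 25 enolises to the phenol. The closest known reaction is the union of 3-aryl or 4-alkyl cyclobutenones with alkoxyacetylenes at 80 °C to give resorcinol monoethers. No stereocentre is set, since the racemic sp3 carbons of 15, 23 and 25 all become aromatic carbons. The step needs regioselectivity in the ketene–alkyne union and chemoselectivity for the alkyne over the prenyl and vinyl alkenes; the polarisation of the ynol ether secures the first (hydrogen ends at C4' between the oxygens, both prenyl groups beside C1'), and the much higher ketenophilicity of an ynol ether, together with the outward rotation that keeps the C4 prenyl group away from the ketene, secures the second. The bath is held at 80 °C and 21 is used in excess because ynol ethers with a β-hydrogen begin to lose alkene by retro-ene reaction near 100 °C.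

Step 11
Reactants: 26 target as its 3'-[2-(trimethylsilyl)ethyl] ether 4,6-bis(triisopropylsilyl) ether
Product: 28 2-[3,5-dihydroxy-2,6-bis(3-methylbut-2-en-1-yl)phenyl]-7-(2-methylbut-3-en-2-yl)-1-benzofuran-4,6-diol (target), via monoether triol 27 (not isolated)
Conditions: TBAF, THF, 20 °C; then DMF, 80 °C, argon; aq. NH4Cl
Reagents that add atoms: none
Why: Fluoride cleaves the two aryl silyl ethers at room temperature and, on warming, attacks the trimethylsilyl group of the 2-(trimethylsilyl)ethyl ether to trigger β-elimination of ethylene and the phenoxide (fluoride-induced fragmentation), so all phenols should be freed without acid, which ortho-prenyl phenols do not tolerate.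

**Compound list**

1 | 2,4,6-trihydroxybenzaldehyde | O=Cc1c(O)cc(O)cc1O | starting material
2 | 1-bromo-3-methylbut-2-ene (prenyl bromide) | CC(C)=CCBr | starting material
3 | 2,6-dihydroxy-4-[(3-methylbut-2-en-1-yl)oxy]benzaldehyde | O=Cc1c(O)cc(OCC=C(C)C)cc1O | intermediate
4 | 2,4,6-trihydroxy-3-(2-methylbut-3-en-2-yl)benzaldehyde | O=Cc1c(O)cc(O)c(C(C)(C)C=C)c1O | intermediate
5 | 2-hydroxy-3-(2-methylbut-3-en-2-yl)-4,6-bis[(triisopropylsilyl)oxy]benzaldehyde | O=Cc1c(O[Si](C(C)C)(C(C)C)C(C)C)cc(O[Si](C(C)C)(C(C)C)C(C)C)c(C(C)(C)C=C)c1O | intermediate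
6 | 2-(2,2-dibromoethenyl)-6-(2-methylbut-3-en-2-yl)-3,5-bis[(triisopropylsilyl)oxy]phenol | BrC(Br)=Cc1c(O[Si](C(C)C)(C(C)C)C(C)C)cc(O[Si](C(C)C)(C(C)C)C(C)C)c(C(C)(C)C=C)c1O | intermediate
7 | 2-bromo-7-(2-methylbut-3-en-2-yl)-4,6-bis[(triisopropylsilyl)oxy]-1-benzofuran | C=CC(C)(C)c1c(O[Si](C(C)C)(C(C)C)C(C)C)cc(O[Si](C(C)C)(C(C)C)C(C)C)c2cc(Br)oc12 | intermediate
8 | ethoxyacetylene (ethoxyethyne) | C#COCC | starting material
9 | lithium ethoxyacetylide (not isolated) | [Li]C#COCC | intermediate
10 | 1-ethoxy-5-methylhex-4-en-1-yne | CCOC#CCC=C(C)C | intermediate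
11 | prenylketene, 5-methylhexa-1,4-dien-1-one (not isolated) | O=C=CCC=C(C)C | intermediate
12 | 3-ethoxy-2,4-bis(3-methylbut-2-en-1-yl)cyclobut-2-en-1-one, racemic at C4 | CCOC1=C(CC=C(C)C)C(=O)C1CC=C(C)C | intermediate
13 | 2-lithio-7-(2-methylbut-3-en-2-yl)-4,6-bis[(triisopropylsilyl)oxy]-1-benzofuran (not isolated) | [Li]c1cc2c(O[Si](C(C)C)(C(C)C)C(C)C)cc(O[Si](C(C)C)(C(C)C)C(C)C)c(C(C)(C)C=C)c2o1 | intermediate
14 | 1-(benzofuran-2-yl)-3-ethoxy-2,4-diprenylcyclobut-2-en-1-ol adduct, racemic mixture of diastereomers (not isolated) | CCOC1=C(CC=C(C)C)C(O)(c2cc3c(O[Si](C(C)C)(C(C)C)C(C)C)cc(O[Si](C(C)C)(C(C)C)C(C)C)c(C(C)(C)C=C)c3o2)C1CC=C(C)C | intermediate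
15 | 3-[7-(2-methylbut-3-en-2-yl)-4,6-bis[(triisopropylsilyl)oxy]-1-benzofuran-2-yl]-2,4-bis(3-methylbut-2-en-1-yl)cyclobut-2-en-1-one, racemic at C4 | O=C1C(CC=C(C)C)C(c2cc3c(O[Si](C(C)C)(C(C)C)C(C)C)cc(O[Si](C(C)C)(C(C)C)C(C)C)c(C(C)(C)C=C)c3o2)=C1CC=C(C)C | intermediate
16 | 2-(trimethylsilyl)ethanol | C[Si](C)(C)CCO | starting material
17 | trichloroethylene | ClC=C(Cl)Cl | starting material
18 | (E)-1,2-dichlorovinyl 2-(trimethylsilyl)ethyl ether (not isolated) | Cl/C=C(/Cl)OCC[Si](C)(C)C | intermediate
19 | chloroethynyl 2-(trimethylsilyl)ethyl ether (not isolated) | ClC#COCC[Si](C)(C)C | intermediate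
20 | lithium [2-(trimethylsilyl)ethoxy]acetylide (not isolated) | [Li]C#COCC[Si](C)(C)C | intermediate
21 | trimethyl[2-(ethynyloxy)ethyl]silane | C#COCC[Si](C)(C)C | intermediate
22 | vinylketene O=C=C(prenyl)–C(aryl)=CH(prenyl), prenyl on the alkene trans to the ketene-bearing carbon (not isolated) | O=C=C(CC=C(C)C)/C(=C/CC=C(C)C)c1cc2c(O[Si](C(C)C)(C(C)C)C(C)C)cc(O[Si](C(C)C)(C(C)C)C(C)C)c(C(C)(C)C=C)c2o1 | intermediate
23 | 4-(1-arylalkenyl)-4-prenyl-3-[2-(trimethylsilyl)ethoxy]cyclobut-2-en-1-one, racemic (not isolated) | O=C1C=C(OCC[Si](C)(C)C)C1(CC=C(C)C)/C(=C/CC=C(C)C)c1cc2c(O[Si](C(C)C)(C(C)C)C(C)C)cc(O[Si](C(C)C)(C(C)C)C(C)C)c(C(C)(C)C=C)c2o1 | intermediate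
24 | dienylketene, ketene CH and aryl-bearing alkene on the same side of the central C=C (not isolated) | O=C=C/C(OCC[Si](C)(C)C)=C(CC=C(C)C)\C(=C\CC=C(C)C)c1cc2c(O[Si](C(C)C)(C(C)C)C(C)C)cc(O[Si](C(C)C)(C(C)C)C(C)C)c(C(C)(C)C=C)c2o1 | intermediate
25 | 4-aryl-3,5-diprenyl-2-alkoxy... cyclohexa-2,4-dien-1-one: 4-(benzofuran-2-yl)-3,5... written out as 3-[2-(trimethylsilyl)ethoxy]-4,6-diprenyl-5-arylcyclohexa-2,4-dien-1-one, racemic at C6 (not isolated) | O=C1C=C(OCC[Si](C)(C)C)C(CC=C(C)C)=C(c2cc3c(O[Si](C(C)C)(C(C)C)C(C)C)cc(O[Si](C(C)C)(C(C)C)C(C)C)c(C(C)(C)C=C)c3o2)C1CC=C(C)C | intermediate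
26 | 2-[3-hydroxy-2,6-bis(3-methylbut-2-en-1-yl)-5-[2-(trimethylsilyl)ethoxy]phenyl]-7-(2-methylbut-3-en-2-yl)-4,6-bis[(triisopropylsilyl)oxy]-1-benzofuran | C=CC(C)(C)c1c(O[Si](C(C)C)(C(C)C)C(C)C)cc(O[Si](C(C)C)(C(C)C)C(C)C)c2cc(-c3c(CC=C(C)C)c(OCC[Si](C)(C)C)cc(O)c3CC=C(C)C)oc12 | intermediate
27 | 3'-[2-(trimethylsilyl)ethyl] ether of the target, 4,6,5'-triol (not isolated) | C=CC(C)(C)c1c(O)cc(O)c2cc(-c3c(CC=C(C)C)c(OCC[Si](C)(C)C)cc(O)c3CC=C(C)C)oc12 | intermediate
28 | 2-[3,5-dihydroxy-2,6-bis(3-methylbut-2-en-1-yl)phenyl]-7-(2-methylbut-3-en-2-yl)-1-benzofuran-4,6-diol (CNP0115465.0, achiral) | C=CC(C)(C)c1c(O)cc(O)c2cc(-c3c(CC=C(C)C)c(O)cc(O)c3CC=C(C)C)oc12 | target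

**Step count**

Total: 11 steps. Longest linear sequence: 8 steps (steps 1, 2, 3, 4, 5, 8, 10, 11); steps 6–7 and step 9 are side branches.

**Steps most likely to fail**

Step 10. Ynol ether 21 may be lost by retro-ene fragmentation (to vinyltrimethylsilane and ketene) faster than 15 opens, so that vinylketene 22 dimerises or adds to its own alkenes, and the ketene released may acetylate the new phenol. The fallback sets out from 15 and 21 and comes back at 26. A degassed solution of 15 and 21 in benzene is irradiated at 20 °C through Pyrex with a medium-pressure mercury lamp; light-driven four-electron opening of cyclobutenones to vinylketenes is a known alternative trigger for this benzannulation, and it lets 22 be captured at a temperature at which 21 is stable. Excess 21 is then removed in vacuum, and vinylcyclobutenone 23, now isolated, is heated alone in toluene at 80 °C to run 24 → 25 → 26. No compound outside the list is made (F0).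

Step 2. The rearranged product may react on: one of the two hydroxyls flanking the new 1,1-dimethylallyl group can add to its vinyl group, or the ether can cleave with loss of isoprene. The fallback sets out from 3 and comes back at 7; it postpones the rearrangement until only one free phenol can flank the new group. Ramirez olefination of 3 (CBr4, PPh3, Zn) gives 2-(2,2-dibromoethenyl)-5-[(3-methylbut-2-en-1-yl)oxy]benzene-1,3-diol F1. Its two hydroxyls are equivalent, so copper-catalysed C–O coupling (CuI, K3PO4, THF, 80 °C) gives a single 2-bromo-6-[(3-methylbut-2-en-1-yl)oxy]-1-benzofuran-4-ol F2. Silylation (TIPSOTf, 2,6-lutidine) gives 2-bromo-6-[(3-methylbut-2-en-1-yl)oxy]-4-[(triisopropylsilyl)oxy]-1-benzofuran F3. Claisen rearrangement of F3 (N,N-diethylaniline, 180 °C) can only go ortho, since the para position is the ring-fusion carbon C3a; C7 should be preferred over C5, which is shielded by the neighbouring silyloxy group. This gives 2-bromo-7-(2-methylbut-3-en-2-yl)-4-[(triisopropylsilyl)oxy]-1-benzofuran-6-ol F4, and a second silylation gives 7.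

Step 11. Fragmentation of the 2-(trimethylsilyl)ethyl ether may stall: once the silyl ethers are gone ring B is a phenoxide, a poorer leaving group, and forcing may degrade the polyphenol. The fallback sets out from 15 and comes back at 28, replacing steps 10 and 11. Benzannulation of 15 with ethoxyacetylene 8 (toluene, 80 °C, where this ynol ether is stable) gives 2-[3-ethoxy-5-hydroxy-2,6-bis(3-methylbut-2-en-1-yl)phenyl]-7-(2-methylbut-3-en-2-yl)-4,6-bis[(triisopropylsilyl)oxy]-1-benzofuran F5. TBAF in THF at 20 °C removes the silyl groups to give 2-[3-ethoxy-5-hydroxy-2,6-bis(3-methylbut-2-en-1-yl)phenyl]-7-(2-methylbut-3-en-2-yl)-1-benzofuran-4,6-diol F6. The ethyl ether is then cleaved by Grignard dealkylation (MeMgI, solvent stripped, melt at 160 °C, then aq. NH4Cl) to give 28; this method is known to dealkylate resorcinol ethers that already carry a magnesium phenoxide and to leave trisubstituted alkenes alone.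

**Further compounds**

F0 | step 10 | none | none
F1 | step 2 | 2-(2,2-dibromoethenyl)-5-[(3-methylbut-2-en-1-yl)oxy]benzene-1,3-diol | BrC(Br)=Cc1c(O)cc(OCC=C(C)C)cc1O
F2 | step 2 | 2-bromo-6-[(3-methylbut-2-en-1-yl)oxy]-1-benzofuran-4-ol | Oc1cc(OCC=C(C)C)cc2oc(Br)cc12
F3 | step 2 | 2-bromo-6-[(3-methylbut-2-en-1-yl)oxy]-4-[(triisopropylsilyl)oxy]-1-benzofuran | CC(C)=CCOc1cc(O[Si](C(C)C)(C(C)C)C(C)C)c2cc(Br)oc2c1
F4 | step 2 | 2-bromo-7-(2-methylbut-3-en-2-yl)-4-[(triisopropylsilyl)oxy]-1-benzofuran-6-ol | C=CC(C)(C)c1c(O)cc(O[Si](C(C)C)(C(C)C)C(C)C)c2cc(Br)oc12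
F5 | step 11 | 2-[3-ethoxy-5-hydroxy-2,6-bis(3-methylbut-2-en-1-yl)phenyl]-7-(2-methylbut-3-en-2-yl)-4,6-bis[(triisopropylsilyl)oxy]-1-benzofuran | C=CC(C)(C)c1c(O[Si](C(C)C)(C(C)C)C(C)C)cc(O[Si](C(C)C)(C(C)C)C(C)C)c2cc(-c3c(CC=C(C)C)c(OCC)cc(O)c3CC=C(C)C)oc12
F6 | step 11 | 2-[3-ethoxy-5-hydroxy-2,6-bis(3-methylbut-2-en-1-yl)phenyl]-7-(2-methylbut-3-en-2-yl)-1-benzofuran-4,6-diol | C=CC(C)(C)c1c(O)cc(O)c2cc(-c3c(CC=C(C)C)c(OCC)cc(O)c3CC=C(C)C)oc12
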